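**Plan**

1. Labels: the dioxane is O1–O2–C3–C4–C5–C6; C3 carries the propanoate (C2 with its methyl, C1 the ester carbon); C6 carries a methyl group and the C7–C8 link to the cyclohexenone ring.
2. Enabling feature: C6 is bonded to O1, C5, CH3 and C7, so it is a methyl ketone carbon in disguise, and O2–C3–C4–C5 is an allylic hydroperoxide in disguise. With C7≡C8 as an alkyne and C4=C5 as a Z-vinylsilane, the ring can be cut at O1–C6 and C5–C6.
3. Retrosynthesis: ester → acid → primary alcohol → silyl ether at C1; the C4–C5 and C7–C8 single bonds → ring alkene and alkyne (17); 17 → hydroperoxide 9 + ynone ketal 15.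
4. Forward: 9 in six steps from a syn-aldol of 3-(trimethylsilyl)propynal; 15 in four steps from β-cyclocitral; their union in step 11 closes the only ring made in the route; diimide, desilylation, oxidation and esterification finish.
5. Stereochemistry: C2 and the C3 carbinol come from the (R)-benzyloxazolidinone syn-aldol; C3 is then inverted by SN2 with hydroperoxide anion; C6 is relayed from C3 in the chair-like ring closure.
6. C1 travels as a silyl ether and becomes the methyl ester last, because a β-sulfonyloxy or β-hydroperoxy ester would be eliminated or perhydrolysed in alkaline hydrogen peroxide.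

Key step: step 11

Remark: the labels C1–C8, O1 and O2 used in the Why lines are those of line 1 of the plan, not IUPAC locants.

**Step 1**
Reactants: 1 (4R)-4-benzyl-3-propanoyl-1,3-oxazolidin-2-one; 2 3-(trimethylsilyl)propynal
Product: 4 (4R)-4-benzyl-3-[(2R,3R)-3-hydroxy-2-methyl-5-(trimethylsilyl)pent-4-ynoyl]-1,3-oxazolidin-2-one, via Z-dibutylboron enolate 3 (not isolated)
Conditions: n-Bu2BOTf, i-Pr2NEt, CH2Cl2, 0 °C; 2, −78 → 0 °C; pH 7 buffer, MeOH, 30% H2O2, 0 °C
Reagents that add atoms: none
Why: Evans syn-aldol reaction, in which the Z-boron enolate adds through a Zimmerman–Traxler chair on the face away from the benzyl group, so the (R)-auxiliary should set 2R and 3R (syn) with the reactive, non-enolizable ynal.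

**Step 2**
Reactants: 4
Product: 5 (2S,3R)-2-methyl-5-(trimethylsilyl)pent-4-yne-1,3-diol
Conditions: LiBH4, MeOH (1 equiv), THF, 0 °C
Reagents that add atoms: none
Why: Reductive cleavage of the N-acyloxazolidinone by borohydride gives the 1,3-diol and returns the auxiliary without touching the alkynylsilane or either stereocentre (C2 becomes S only by a change of CIP priorities).

**Step 3**
Reactants: 5
Product: 6 (3R,4S)-5-[(tert-butyldimethylsilyl)oxy]-4-methyl-1-(trimethylsilyl)pent-1-yn-3-ol
Conditions: TBSCl (1.05 equiv), imidazole, CH2Cl2, −20 → 0 °C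
Reagents that add atoms: tert-butyldimethylsilyl chloride, CC(C)(C)[Si](C)(C)Cl
Why: Silyl ether formation is selective for the primary hydroxyl over the hindered secondary propargylic one and gives a C1 protecting group that tolerates alkaline peroxide and cold Me3SiOTf.

**Step 4**
Reactants: 6
Product: 7 (1Z,3R,4S)-5-[(tert-butyldimethylsilyl)oxy]-4-methyl-1-(trimethylsilyl)pent-1-en-3-ol
Conditions: H2 (1 atm), Pd/CaCO3 poisoned with Pb(OAc)2, quinoline, EtOAc/hexane, rt
Reagents that add atoms: none
Why: cis semi-hydrogenation of the alkynylsilane on poisoned palladium delivers both hydrogens to one face, so the Z-vinylsilane should form, and its bulk slows over-reduction.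

**Step 5**
Reactants: 7
Product: 8 (1Z,3R,4S)-5-[(tert-butyldimethylsilyl)oxy]-4-methyl-1-(trimethylsilyl)pent-1-en-3-yl methanesulfonate
Conditions: MsCl, Et3N, CH2Cl2, −40 °C; used crude at once
Reagents that add atoms: methanesulfonyl chloride, CS(=O)(=O)Cl
Why: O-sulfonylation of the secondary allylic alcohol forms only an O–S bond, so C3 keeps its configuration, and the cold, crude mesylate is carried on before it can ionize.

**Step 6**
Reactants: 8
Product: 9 tert-butyl{[(2S,3S,4Z)-3-hydroperoxy-2-methyl-5-(trimethylsilyl)pent-4-en-1-yl]oxy}dimethylsilane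
Conditions: 50% aq. H2O2 (large excess), KOH, MeOH/THF, 0 °C → rt
Reagents that add atoms: hydrogen peroxide, OO
Why: SN2 displacement of a secondary sulfonate by hydroperoxide anion inverts C3 (3R mesylate to 3S hydroperoxide); the allylic position speeds substitution, silicon on C5 blocks SN2′ attack, and no ester or other base-labile group is present.

**Step 7**
Reactants: 10 β-cyclocitral (2,6,6-trimethylcyclohex-1-ene-1-carbaldehyde)
Product: 11 2-(2,2-dibromoethenyl)-1,3,3-trimethylcyclohex-1-ene
Conditions: CBr4, PPh3, Zn, CH2Cl2, 0 °C → rt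
Reagents that add atoms: carbon tetrabromide, BrC(Br)(Br)Br
Why: Corey–Fuchs dibromo-olefination (Wittig-type reaction of Ph3P=CBr2) of a non-enolizable aldehyde.

**Step 8**
Reactants: 11
Product: 13 4-(2,6,6-trimethylcyclohex-1-en-1-yl)but-3-yn-2-one, via lithium acetylide 12 (not isolated)
Conditions: n-BuLi (2.1 equiv), THF, −78 → 0 °C; MeC(O)N(OMe)Me, −78 → 0 °C; 1 M HCl
Reagents that add atoms: N-methoxy-N-methylacetamide, CC(=O)N(C)OC
Why: Bromine–lithium exchange and Fritsch–Buttenberg–Wiechell rearrangement (second stage of the Corey–Fuchs sequence) give the acetylide, which is acylated once in a Weinreb ketone synthesis.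

**Step 9**
Reactants: 13
Product: 14 2-(3,3-dimethoxybut-1-yn-1-yl)-1,3,3-trimethylcyclohex-1-ene
Conditions: HC(OMe)3, MeOH, TsOH·H2O (cat.), rt; NaHCO3
Reagents that add atoms: trimethyl orthoformate, COC(OC)OC; methanol, CO
Why: Acid-catalysed ketalization driven by the orthoester as water scavenger; the ketal removes the ynone as a Michael acceptor and pre-activates C6 for step 11.

**Step 10**
Reactants: 14
Product: 15 3-(3,3-dimethoxybut-1-yn-1-yl)-2,4,4-trimethylcyclohex-2-en-1-one
Conditions: t-BuOOH (70% aq.), Rh2(C6H10NO)4 (dirhodium tetracaprolactamate, 1 mol %), K2CO3, CH2Cl2, rt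
Reagents that add atoms: tert-butyl hydroperoxide, CC(C)(C)OO
Why: Allylic C–H oxidation by tert-butylperoxyl radicals should take the ring CH2 next to the methyl-bearing alkene carbon to the enone, since the other ring flank is quaternary and the carbonate buffer protects the ketal.

**Step 11**
Reactants: 9; 15
Product: 17 tert-butyl{(2S)-2-[(3R,6S)-6-methyl-6-[(2,6,6-trimethyl-3-oxocyclohex-1-en-1-yl)ethynyl]-3,6-dihydro-1,2-dioxin-3-yl]propoxy}dimethylsilane, via mixed methyl peroxyketal 16 (not isolated)
Conditions: Me3SiOTf (1.2 equiv), 2,6-di-tert-butyl-4-methylpyridine (1.5 equiv), 4 Å MS, CH2Cl2 (0.05 M), −78 → −40 °C; Et3N, −78 °C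
Reagents that add atoms: none
Why: Proposed new method: Me3SiOTf ionizes ketal 15 and the hydroperoxide oxygen of 9 (free or O-silylated in the flask) is captured to give peroxyketal 16 (O1–C6 bond); a second ionization gives a propargylic peroxycarbenium ion that is attacked at C6 by the silicon-bearing carbon C5 of the Z-vinylsilane (C5–C6 bond), and the β-silyl cation at C4 sheds Me3Si+ to leave the C4=C5 alkene. The closest known reaction types are the silyl-Prins cyclization of Z-vinylsilyl homoallylic alcohols with carbonyl compounds to 3,6-dihydro-2H-pyrans and the Lewis-acid-mediated capture of peroxycarbenium ions by alkenes and allylsilanes. The 3,6-dihydro-1,2-dioxine closes in a 6-endo cation–olefin mode, because attack at the far alkyne carbon would need an eight-membered cyclic allene. The new stereocentre C6 should be set by C3 through a chair-like transition state in which the C3 side chain is pseudoequatorial and the slim alkyne, not the methyl group, lies syn to O2 in the pseudoaxial site, so that C7 ends cis to the C3 side chain (6S). The step needs ipso attack and this cis relay: the Z geometry holds the C5–Si bond parallel to the empty orbital growing at C4 (β-silicon effect), the preformed ketal is ionized far faster than the ring enone can engage the hydroperoxide, and the hindered pyridine keeps triflic acid from protodesilylating 9 or re-ionizing the tertiary C6–O bond of 17. C3 is untouched (its descriptor changes from S to R only because silicon is lost).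

**Step 12**
Reactants: 17
Product: 18 tert-butyl{(2S)-2-[(3R,6R)-6-methyl-6-[2-(2,6,6-trimethyl-3-oxocyclohex-1-en-1-yl)ethyl]-1,2-dioxan-3-yl]propoxy}dimethylsilane
Conditions: KO2CN=NCO2K (large excess, in portions), AcOH, MeOH/CH2Cl2, 0 °C → rt
Reagents that add atoms: none
Why: Diimide reduction transfers H2 in a concerted syn fashion to the cis ring alkene and twice to the alkyne, while the O–O bond and the tetrasubstituted enone alkene are inert to diimide and no stereocentre is touched.

**Step 13**
Reactants: 18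
Product: 19 (2S)-2-[(3R,6R)-6-methyl-6-[2-(2,6,6-trimethyl-3-oxocyclohex-1-en-1-yl)ethyl]-1,2-dioxan-3-yl]propan-1-ol
Conditions: HF·pyridine, pyridine, THF, 0 °C → rt
Reagents that add atoms: none
Why: Fluoride-mediated silyl ether cleavage under buffered, non-basic conditions avoids base-induced Kornblum–DeLaMare fragmentation of the secondary peroxide.

**Step 14**
Reactants: 19
Product: 21 (2R)-2-[(3R,6R)-6-methyl-6-[2-(2,6,6-trimethyl-3-oxocyclohex-1-en-1-yl)ethyl]-1,2-dioxan-3-yl]propanoic acid, via aldehyde 20 (not isolated)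
Conditions: TEMPO (cat.), PhI(OAc)2, MeCN/pH 7 buffer, rt
Reagents that add atoms: water, O
Why: Oxoammonium-catalysed (TEMPO) oxidation takes the primary alcohol through the aldehyde hydrate to the acid in a near-neutral medium, which should avoid epimerization at C2 and β-elimination of the peroxide.

**Step 15**
Reactants: 21
Product: 22 methyl (2R)-2-[(3R,6R)-6-methyl-6-[2-(2,6,6-trimethyl-3-oxocyclohex-1-en-1-yl)ethyl]-1,2-dioxan-3-yl]propanoate (diacarperoxide A)
Conditions: Me3SiCHN2, MeOH/toluene, 0 °C
Reagents that add atoms: (trimethylsilyl)diazomethane, C[Si](C)(C)C=[N+]=[N-]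
Why: O-methylation of the carboxylic acid by diazomethane released from Me3SiCHN2 and methanol is neutral and leaves the peroxide and C2 untouched.

**Compound list**

1 | (4R)-4-benzyl-3-propanoyl-1,3-oxazolidin-2-one | CCC(=O)N1[C@H](Cc2ccccc2)COC1=O | starting material
2 | 3-(trimethylsilyl)propynal | C[Si](C)(C)C#CC=O | starting material
3 | Z-dibutylboron enolate of 1 | C/C=C(\OB(CCCC)CCCC)N1[C@H](Cc2ccccc2)COC1=O | intermediate
4 | (4R)-4-benzyl-3-[(2R,3R)-3-hydroxy-2-methyl-5-(trimethylsilyl)pent-4-ynoyl]-1,3-oxazolidin-2-one | O=C1OC[C@@H](Cc2ccccc2)N1C(=O)[C@H](C)[C@@H](O)C#C[Si](C)(C)C | intermediate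
5 | (2S,3R)-2-methyl-5-(trimethylsilyl)pent-4-yne-1,3-diol | OC[C@H](C)[C@@H](O)C#C[Si](C)(C)C | intermediate
6 | (3R,4S)-5-[(tert-butyldimethylsilyl)oxy]-4-methyl-1-(trimethylsilyl)pent-1-yn-3-ol | CC(C)(C)[Si](C)(C)OC[C@H](C)[C@@H](O)C#C[Si](C)(C)C | intermediate
7 | (1Z,3R,4S)-5-[(tert-butyldimethylsilyl)oxy]-4-methyl-1-(trimethylsilyl)pent-1-en-3-ol | CC(C)(C)[Si](C)(C)OC[C@H](C)[C@@H](O)/C=C\[Si](C)(C)C | intermediate
8 | (1Z,3R,4S)-5-[(tert-butyldimethylsilyl)oxy]-4-methyl-1-(trimethylsilyl)pent-1-en-3-yl methanesulfonate | CC(C)(C)[Si](C)(C)OC[C@H](C)[C@@H](OS(C)(=O)=O)/C=C\[Si](C)(C)C | intermediate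
9 | tert-butyl{[(2S,3S,4Z)-3-hydroperoxy-2-methyl-5-(trimethylsilyl)pent-4-en-1-yl]oxy}dimethylsilane | CC(C)(C)[Si](C)(C)OC[C@H](C)[C@H](OO)/C=C\[Si](C)(C)C | intermediate
10 | β-cyclocitral | CC1=C(C=O)C(C)(C)CCC1 | starting material
11 | 2-(2,2-dibromoethenyl)-1,3,3-trimethylcyclohex-1-ene | CC1=C(C=C(Br)Br)C(C)(C)CCC1 | intermediate
12 | lithium (2,6,6-trimethylcyclohex-1-en-1-yl)acetylide | [Li]C#CC1=C(C)CCCC1(C)C | intermediate
13 | 4-(2,6,6-trimethylcyclohex-1-en-1-yl)but-3-yn-2-one | CC(=O)C#CC1=C(C)CCCC1(C)C | intermediate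
14 | 2-(3,3-dimethoxybut-1-yn-1-yl)-1,3,3-trimethylcyclohex-1-ene | COC(C)(OC)C#CC1=C(C)CCCC1(C)C | intermediate
15 | 3-(3,3-dimethoxybut-1-yn-1-yl)-2,4,4-trimethylcyclohex-2-en-1-one | COC(C)(OC)C#CC1=C(C)C(=O)CCC1(C)C | intermediate
16 | 3-[3-({(2S,3S,4Z)-1-[(tert-butyldimethylsilyl)oxy]-2-methyl-5-(trimethylsilyl)pent-4-en-3-yl}peroxy)-3-methoxybut-1-yn-1-yl]-2,4,4-trimethylcyclohex-2-en-1-one (both epimers at the ketal carbon) | CC(C)(C)[Si](C)(C)OC[C@H](C)[C@H](OOC(C)(OC)C#CC1=C(C)C(=O)CCC1(C)C)/C=C\[Si](C)(C)C | intermediate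
17 | tert-butyl{(2S)-2-[(3R,6S)-6-methyl-6-[(2,6,6-trimethyl-3-oxocyclohex-1-en-1-yl)ethynyl]-3,6-dihydro-1,2-dioxin-3-yl]propoxy}dimethylsilane | CC(C)(C)[Si](C)(C)OC[C@H](C)[C@H]1C=C[C@@](C)(C#CC2=C(C)C(=O)CCC2(C)C)OO1 | intermediate
18 | tert-butyl{(2S)-2-[(3R,6R)-6-methyl-6-[2-(2,6,6-trimethyl-3-oxocyclohex-1-en-1-yl)ethyl]-1,2-dioxan-3-yl]propoxy}dimethylsilane | CC(C)(C)[Si](C)(C)OC[C@H](C)[C@H]1CC[C@@](C)(CCC2=C(C)C(=O)CCC2(C)C)OO1 | intermediate
19 | (2S)-2-[(3R,6R)-6-methyl-6-[2-(2,6,6-trimethyl-3-oxocyclohex-1-en-1-yl)ethyl]-1,2-dioxan-3-yl]propan-1-ol | OC[C@H](C)[C@H]1CC[C@@](C)(CCC2=C(C)C(=O)CCC2(C)C)OO1 | intermediate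
20 | (2R)-2-[(3R,6R)-6-methyl-6-[2-(2,6,6-trimethyl-3-oxocyclohex-1-en-1-yl)ethyl]-1,2-dioxan-3-yl]propanal | O=C[C@H](C)[C@H]1CC[C@@](C)(CCC2=C(C)C(=O)CCC2(C)C)OO1 | intermediate
21 | (2R)-2-[(3R,6R)-6-methyl-6-[2-(2,6,6-trimethyl-3-oxocyclohex-1-en-1-yl)ethyl]-1,2-dioxan-3-yl]propanoic acid | OC(=O)[C@H](C)[C@H]1CC[C@@](C)(CCC2=C(C)C(=O)CCC2(C)C)OO1 | intermediate
22 | methyl (2R)-2-[(3R,6R)-6-methyl-6-[2-(2,6,6-trimethyl-3-oxocyclohex-1-en-1-yl)ethyl]-1,2-dioxan-3-yl]propanoate (diacarperoxide A) | COC(=O)[C@H](C)[C@H]1CC[C@@](C)(CCC2=C(C)C(=O)CCC2(C)C)OO1 | target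

**Step count**

Total: 15 steps. Longest linear sequence: 11 steps (steps 1–6 and 11–15); steps 7–10 form the four-step branch to 15.

**Steps most likely to fail**

Step 11 (proposed new method). Ionization may stop at peroxyketal 16 or be diverted to acid-induced peroxide cleavage (Hock-type), and facial discrimination at C6 between methyl and alkyne may be poor. The fallback uses known reactions only, sets out from 6 and 15 and comes back at 18; it closes the ring at O2–C3 by intramolecular SN2 instead of at C5–C6. Aqueous acid (PPTS, acetone/H2O) hydrolyses ketal 15 to 2,4,4-trimethyl-3-(3-oxobut-1-yn-1-yl)cyclohex-2-en-1-one F1. MeLi·LiBr (2.2 equiv, THF) deprotonates 6 and cleaves its C–Si bond, and the resulting alkoxide acetylide adds at −78 °C to the ynone carbonyl of F1, the more electrophilic and less hindered of its two ketones, to give diyne diol F2 as both C6 epimers. Hydrogenation (H2, Pd/C, EtOAc) saturates both alkynes and should spare the tetrasubstituted enone, giving saturated 1,4-diol F3. MsCl/Et3N at −20 °C sulfonylates only the secondary hydroxyl to give secondary mesylate F4, which is used at once. 50% H2O2 with catalytic H2SO4 exchanges the tertiary hydroxyl for a hydroperoxide by way of the tertiary cation, giving tertiary hydroperoxide F5. Cs2CO3 in DMF then closes the 1,2-dioxane by 6-exo-tet displacement of the mesylate with inversion at C3. This should give 18 together with its C6 epimer, to be separated by chromatography; material that loses its silyl ether in the acidic step arrives as 19.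

Step 6. The allylic mesylate may ionize or be solvolysed by methanol or water, which would erode the configuration at C3; it may also eliminate to the silyl diene, or the product may be alkylated a second time to a dialkyl peroxide. The fallback sets out from 8 and comes back at 9; it alkylates a protected hydroperoxide in an aprotic medium and unmasks it in a separate operation. 2-Methoxypropan-2-yl hydroperoxide with CsOH·H2O in DMF at 0 °C should displace the mesylate with inversion to give mixed peroxyketal F6, which cannot be alkylated twice. AcOH/THF/H2O at rt then releases 9 with loss of acetone and methanol.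

Step 12. Diimide may reduce the ring alkene but stall at the hindered alkyne, or at the cis-alkene derived from it, while disproportionation consumes the reagent. The fallback sets out from 17 and comes back at 18; it splits the reduction between two reagents. The diimide treatment is stopped once the ring alkene has gone, giving alkynyl 1,2-dioxane F7. Heterogeneous hydrogenation (H2, 1 atm, PtO2, EtOAc, short contact time) then takes the alkyne to the alkane; a saturated, non-allylic dialkyl peroxide and a tetrasubstituted enone are expected to survive these conditions.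

**Further compounds**

F1 | step 11 | 2,4,4-trimethyl-3-(3-oxobut-1-yn-1-yl)cyclohex-2-en-1-one | CC(=O)C#CC1=C(C)C(=O)CCC1(C)C
F2 | step 11 | 3-[(6R,7S)-8-[(tert-butyldimethylsilyl)oxy]-3,6-dihydroxy-3,7-dimethylocta-1,4-diyn-1-yl]-2,4,4-trimethylcyclohex-2-en-1-one (both epimers at the tertiary carbinol) | CC(C)(C)[Si](C)(C)OC[C@H](C)[C@@H](O)C#CC(C)(O)C#CC1=C(C)C(=O)CCC1(C)C
F3 | step 11 | 3-[(6S,7S)-8-[(tert-butyldimethylsilyl)oxy]-3,6-dihydroxy-3,7-dimethyloctyl]-2,4,4-trimethylcyclohex-2-en-1-one (both epimers at the tertiary carbinol) | CC(C)(C)[Si](C)(C)OC[C@H](C)[C@@H](O)CCC(C)(O)CCC1=C(C)C(=O)CCC1(C)C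
F4 | step 11 | (2S,3S)-1-[(tert-butyldimethylsilyl)oxy]-6-hydroxy-2,6-dimethyl-8-(2,6,6-trimethyl-3-oxocyclohex-1-en-1-yl)octan-3-yl methanesulfonate (both epimers at C6) | CC(C)(C)[Si](C)(C)OC[C@H](C)[C@@H](OS(C)(=O)=O)CCC(C)(O)CCC1=C(C)C(=O)CCC1(C)C
F5 | step 11 | (2S,3S)-1-[(tert-butyldimethylsilyl)oxy]-6-hydroperoxy-2,6-dimethyl-8-(2,6,6-trimethyl-3-oxocyclohex-1-en-1-yl)octan-3-yl methanesulfonate (both epimers at C6) | CC(C)(C)[Si](C)(C)OC[C@H](C)[C@@H](OS(C)(=O)=O)CCC(C)(OO)CCC1=C(C)C(=O)CCC1(C)C
F6 | step 6 | tert-butyl{[(2S,3S,4Z)-3-[(2-methoxypropan-2-yl)peroxy]-2-methyl-5-(trimethylsilyl)pent-4-en-1-yl]oxy}dimethylsilane | CC(C)(C)[Si](C)(C)OC[C@H](C)[C@H](OOC(C)(C)OC)/C=C\[Si](C)(C)C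
F7 | step 12 | tert-butyl{(2S)-2-[(3R,6S)-6-methyl-6-[(2,6,6-trimethyl-3-oxocyclohex-1-en-1-yl)ethynyl]-1,2-dioxan-3-yl]propoxy}dimethylsilane | CC(C)(C)[Si](C)(C)OC[C@H](C)[C@H]1CC[C@@](C)(C#CC2=C(C)C(=O)CCC2(C)C)OO1
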